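**Retrosynthetic overview**
1. S–S bond. The disulfide between the two C5 atoms is cut last, giving two identical imidazole-5-thiolates 11.
2. Imidazole ring. Thiolate 11 is the Dimroth isomer of 2-amino-5-(methylamino)thiazole 9. The swap breaks S–C2 and forms N1–C2, and the C5–S bond is never broken.
3. Thiazole ring. It is cut at C4–N3, C4–C5 and C5–S into three components. The inviting feature is that C5 of each imidazole carries both S and N1–CH3, so it is an isocyanide carbon after α-addition. In addition, S, C2, the 2-NH2 and N3 add up to exactly one thiourea, and C4 with its aryl group is 4-methoxybenzaldehyde.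
4. Ring order. The thiazole is formed in step 2. Both imidazoles and the S–S link are formed in step 3. Methyl isocyanide is made in step 1.

Key step: step 2

Remark: the target has no stereocentre and no configurationally stable axis, because the disulfide helicity inverts freely. It is achiral, so no enantioselective step is needed.

**Step 1**
Reactants: 1 N-methylformamide
Product: 2 methyl isocyanide
Conditions: TsCl (1.5 equiv), quinoline, 75 °C, 15 mmHg, product distilled into a −78 °C trap; kept cold as a MeCN solution
Reagents that add atoms: none
Why: This is a formamide dehydration (Ugi-type isocyanide synthesis: O-sulfonylation, then base-induced α-elimination), and the high-boiling base lets the volatile isocyanide distil out as it forms.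

**Step 2**
Reactants: 3 4-methoxybenzaldehyde; 4 thiourea; 2 methyl isocyanide
Product: 8 2-amino-4-(4-methoxyphenyl)-5-(methylamino)thiazole hydrochloride, via N-(4-methoxybenzylidene)thiourea 5 (not isolated), via N-methyl-2-(4-methoxyphenyl)-2-thioureidoacetonitrilium chloride 6 (not isolated), via 2-amino-4-(4-methoxyphenyl)-5-(methylimino)-2-thiazoline 7 (not isolated)
Conditions: 3, 4, TMSCl (2.2 equiv), MeCN/DMF 4:1, rt, 30 min; then 2 added slowly, 0 °C to rt, closed flask, Ar; Et2O, filtration
Reagents that add atoms: chlorotrimethylsilane, C[Si](C)(C)Cl
Why: Proposed new method: TMSCl binds the water of condensation and releases HCl, so 3 and 4 give the N-protonated form of thiocarbamoyl imine 5 (the electrophile of the Biginelli reaction), the carbon of isocyanide 2 adds to its benzylic carbon (C4–C5 bond) to give nitrilium ion 6, the thiocarbonyl sulfur closes on the nitrilium carbon (C5–S bond) to give 7, and a proton shift from the benzylic C4–H aromatises 7 to the thiazole, which is caught as salt 8. The closest known reaction types are the Groebke–Blackburn–Bienaymé reaction (aldehyde, amidine and isocyanide, the same formal [4+1] on an N=C–N=C unit made in the flask, also run with TMSCl), the [4+1] cycloaddition of isocyanides with N-acylimines to 5-aminooxazoles, and the acid-promoted condensation of aldehydes, thiourea and alkynes to 2-amino-1,3-thiazines, where the same iminium ion is attacked at carbon and closed through sulfur; what is new is thiourea as the four-atom partner of an isocyanide. The single ring closes in the 5-exo-dig mode (S onto C≡N+, the nitrogen stays outside the ring). No stereocentre has to be controlled, since C4 of 7 forms racemic and becomes sp2 in 8. Three selectivities are needed: the aldehyde carbon must end on N and not on S of thiourea (S-adducts form reversibly and, being protonated isothiouronium ions, could ionise only to a dication), 6 must close through S and not through the far NH2 (sulfur is the kinetic nucleophile of thioureas, as in the Hantzsch synthesis), and the product must not condense again with 3 and 2 as a 2-aminoazole (it is the strongest base in the flask and is withdrawn as its hydrochloride).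

**Step 3**
Reactants: 8 2-amino-4-(4-methoxyphenyl)-5-(methylamino)thiazole hydrochloride (two molecules per molecule of product)
Product: 12 bis[2-amino-4-(4-methoxyphenyl)-1-methylimidazol-5-yl] disulfide (target), via 2-amino-4-(4-methoxyphenyl)-5-(methylamino)thiazole 9 (not isolated), via 2-(cyanoamino)-2-(4-methoxyphenyl)-N-methylthioacetamide 10 (not isolated), via sodium 2-amino-4-(4-methoxyphenyl)-1-methylimidazole-5-thiolate 11 (not isolated)
Conditions: NaOH (2.2 equiv), degassed EtOH/H2O 4:1, Ar, 70 °C; then I2 (0.5 equiv) in EtOH, 0 °C; H2O, filtration
Reagents that add atoms: none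
Why: Base frees 9 and triggers the Cook–Heilbron/Dimroth-type isomerisation of a 5-(alkylamino)thiazole to a 1-alkylimidazole-5-thiolate (E1cB opening of S–C2 to cyanamide–thioamide 10, then 5-exo-dig reclosure through N–CH3; the N-methyl group blocks the alternative S–C5 opening because no neutral nitrile can form, and thiolate formation makes 11 the sink), after which iodine couples two thiolates in a fast, selective thiol-to-disulfide oxidation that should leave the fully substituted 2-aminoimidazole and the anisyl groups untouched.

**Compound list**
1 | N-methylformamide | CNC=O | starting material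
2 | methyl isocyanide | C[N+]#[C-] | intermediate
3 | 4-methoxybenzaldehyde | COc1ccc(C=O)cc1 | starting material
4 | thiourea | NC(N)=S | starting material
5 | (E)-N-(4-methoxybenzylidene)thiourea (reacts in its N-protonated form) | COc1ccc(/C=N/C(N)=S)cc1 | intermediate
6 | N-methyl-2-(4-methoxyphenyl)-2-thioureidoacetonitrilium chloride (racemic, transient) | C[N+]#CC(NC(N)=S)c1ccc(OC)cc1.[Cl-] | intermediate
7 | 2-amino-4-(4-methoxyphenyl)-5-(methylimino)-2-thiazoline (racemic, transient) | CN=C1SC(N)=NC1c1ccc(OC)cc1 | intermediate
8 | 2-amino-4-(4-methoxyphenyl)-5-(methylamino)thiazole hydrochloride | CNc1sc(N)nc1-c1ccc(OC)cc1.Cl | intermediate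
9 | 2-amino-4-(4-methoxyphenyl)-5-(methylamino)thiazole (free base) | CNc1sc(N)nc1-c1ccc(OC)cc1 | intermediate
10 | 2-(cyanoamino)-2-(4-methoxyphenyl)-N-methylthioacetamide (racemic, transient, present as its anion) | CNC(=S)C(NC#N)c1ccc(OC)cc1 | intermediate
11 | sodium 2-amino-4-(4-methoxyphenyl)-1-methylimidazole-5-thiolate | COc1ccc(-c2nc(N)n(C)c2[S-])cc1.[Na+] | intermediate
12 | bis[2-amino-4-(4-methoxyphenyl)-1-methylimidazol-5-yl] disulfide (CNP0150140.0, achiral) | COc1ccc(-c2nc(N)n(C)c2SSc2c(-c3ccc(OC)cc3)nc(N)n2C)cc1 | target

**Total step count:** 3
**Longest linear sequence:** 3 (1 → 2 → 8 → 12)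

**Steps most likely to fail**

1. Step 2 (Proposed new method).
 - What may go wrong: acid-induced solvolysis or polymerisation of the isocyanide may outrun its addition to an iminium ion that is present only in low concentration. The nitrilium ion may close through nitrogen. The product may condense a second time with aldehyde and isocyanide.
 - Fallback: this uses known chemistry, in which the C4–C5 bond comes with a ketone and the C5–N bond is made by substitution. It sets out from 4. Hantzsch condensation of 4 with commercial 2-bromo-4'-methoxyacetophenone (EtOH, reflux) should give 2-amino-4-(4-methoxyphenyl)thiazole F1. Electrophilic bromination of the free C5 position (NBS, MeCN, 0 °C) should give 2-amino-5-bromo-4-(4-methoxyphenyl)thiazole F2. Addition–elimination with excess methylamine (THF/DMF, sealed tube, 60 °C, Ar) is a known reaction of 2-amino-5-halothiazoles with amines and should give 9. The route is rejoined at 9, and step 3 then needs one equivalent less of NaOH.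

2. Step 3.
 - What may go wrong: the S–C2 bond may open slowly, so that the electron-rich free base decays in hot alkali before it isomerises. Hydroxide may attack C2 with loss of ammonia. Oxidation may run past the disulfide stage.
 - Fallback: the imidazole ring is built first and the sulfur is added last. It sets out from 3. A van Leusen oxazole synthesis (TosMIC, K2CO3, MeOH, reflux) should give 5-(4-methoxyphenyl)oxazole F3. N-Methylation (MeOTf, CH2Cl2, rt) should give 5-(4-methoxyphenyl)-3-methyloxazolium triflate F4. Hydrolytic ring opening and deformylation (aq. HCl, reflux) should give 1-(4-methoxyphenyl)-2-(methylamino)ethanone hydrochloride F5. Condensation with cyanamide (H2O/EtOH, pH 4–5, reflux; then base) should give 2-amino-4-(4-methoxyphenyl)-1-methylimidazole F6. Electrophilic sulfenylation of its free C5–H with S2Cl2 (0.5 equiv, AcOH, rt; then aq. NH3) should install both C–S bonds and the S–S bond at once. The route is rejoined at 12.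

3. Step 1.
 - What may go wrong: the volatile isocyanide may be lost in the vacuum distillation. Quinoline may be carried over. The isocyanide may isomerise or polymerise on storage.
 - Fallback: no methyl isocyanide is made, and the N-methyl group is unmasked at the end. It sets out from 3 and 4. These are combined with commercial (trimethylsilyl)methyl isocyanide under the conditions of step 2, which should give 2-amino-4-(4-methoxyphenyl)-5-{[(trimethylsilyl)methyl]amino}thiazole hydrochloride F7. The conditions of step 3 should then give bis{2-amino-4-(4-methoxyphenyl)-1-[(trimethylsilyl)methyl]imidazol-5-yl} disulfide F8. Fluoride-induced protodesilylation (TBAF trihydrate, THF, rt) is known for N-(silylmethyl)azoles and should give 12, where the route is rejoined.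

**Further compounds**
F1 | step 2 | 2-amino-4-(4-methoxyphenyl)thiazole | COc1ccc(-c2csc(N)n2)cc1
F2 | step 2 | 2-amino-5-bromo-4-(4-methoxyphenyl)thiazole | COc1ccc(-c2nc(N)sc2Br)cc1
F3 | step 3 | 5-(4-methoxyphenyl)oxazole | COc1ccc(-c2cnco2)cc1
F4 | step 3 | 5-(4-methoxyphenyl)-3-methyloxazolium triflate | COc1ccc(-c2c[n+](C)co2)cc1.[O-]S(=O)(=O)C(F)(F)F
F5 | step 3 | 1-(4-methoxyphenyl)-2-(methylamino)ethanone hydrochloride | CNCC(=O)c1ccc(OC)cc1.Cl
F6 | step 3 | 2-amino-4-(4-methoxyphenyl)-1-methylimidazole | COc1ccc(-c2cn(C)c(N)n2)cc1
F7 | step 1 | 2-amino-4-(4-methoxyphenyl)-5-{[(trimethylsilyl)methyl]amino}thiazole hydrochloride | C[Si](C)(C)CNc1sc(N)nc1-c1ccc(OC)cc1.Cl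
F8 | step 1 | bis{2-amino-4-(4-methoxyphenyl)-1-[(trimethylsilyl)methyl]imidazol-5-yl} disulfide | COc1ccc(-c2nc(N)n(C[Si](C)(C)C)c2SSc2c(-c3ccc(OC)cc3)nc(N)n2C[Si](C)(C)C)cc1
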